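The dihydrofuran ring (ring B) is cut at O1–C2 and C2–C3. C2 carries the 1-formylvinyl group and lies between the ring oxygen O1 and the benzylic carbinol carbon C3, so it is taken back to the ylide carbon of a chiral 2-(ethoxycarbonyl)allyl sulfonium salt. One (4+1) annulation with a salicylaldehyde should make both bonds, close ring B on the benzene ring (ring A) and set C2 and C3 as the trans alcohol. The precursor is 2-hydroxy-5-[(1R)-1-silyloxyethyl]benzaldehyde: its formyl carbon becomes C3 and its phenol oxygen becomes O1. C3 is inverted later during esterification, and the acrylate is turned into the enal last.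

Key step: step 6

Assumption: compounds 1, 6, 7, 15 and 18 are taken as purchasable; the sulfide is written as its (1S,4S,5S) enantiomer on the assumption that its ylide delivers C2 in the (R) series, and the antipodal sulfide would replace it, with nothing else changed, if a first run showed the opposite sense.

Step 1
Reactants: 1 4-acetoxyacetophenone
Product: 2 4-[(1R)-1-hydroxyethyl]phenyl acetate
Conditions: (S)-2-methyl-CBS-oxazaborolidine [(S)-1-methyl-3,3-diphenyltetrahydro-1H,3H-pyrrolo[1,2-c][1,3,2]oxazaborole] (0.1 equiv), BH3·SMe2 (0.7 equiv), THF, −20 °C; MeOH quench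
Reagents that add atoms: none
Why: Corey–Bakshi–Shibata reduction, in which the oxazaborolidine–borane complex binds the ketone with the aryl group as the large substituent and delivers hydride to the Si face, so the (R)-carbinol should form as it does from acetophenone, while the aryl acetate is too slow towards borane at this temperature to interfere.

Step 2
Reactants: 2 4-[(1R)-1-hydroxyethyl]phenyl acetate
Product: 3 4-[(1R)-1-(tert-butyldimethylsilyloxy)ethyl]phenyl acetate
Conditions: TBSOTf, 2,6-lutidine, CH2Cl2, −78 to 0 °C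
Reagents that add atoms: tert-butyldimethylsilyl triflate, CC(C)(C)[Si](C)(C)OS(=O)(=O)C(F)(F)F
Why: Silyl ether formation on the secondary alcohol with a hindered, non-nucleophilic base that leaves the aryl acetate intact; the O–H bond reacts, so the stereocentre is not involved.

Step 3
Reactants: 3 4-[(1R)-1-(tert-butyldimethylsilyloxy)ethyl]phenyl acetate
Product: 4 4-[(1R)-1-(tert-butyldimethylsilyloxy)ethyl]phenol
Conditions: K2CO3 (0.3 equiv), MeOH, 0 °C to rt; NH4Cl work-up
Reagents that add atoms: none
Why: Base-catalysed transesterification (methanolysis) removes an aryl acetate far faster than an alkyl silyl ether is attacked, and silanolate is too poor a leaving group for the phenoxide to expel it as a quinone methide.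

Step 4
Reactants: 4 4-[(1R)-1-(tert-butyldimethylsilyloxy)ethyl]phenol
Product: 5 2-hydroxy-5-[(1R)-1-(tert-butyldimethylsilyloxy)ethyl]benzaldehyde
Conditions: MgCl2, Et3N, (CH2O)n, THF, reflux; cold aqueous citric acid work-up
Reagents that add atoms: paraformaldehyde (reacting as formaldehyde), C=O
Why: Magnesium-mediated ortho-formylation (Casnati–Skattebøl reaction), in which the magnesium phenoxide directs formaldehyde to the ortho carbon and a second formaldehyde oxidises the resulting salicyl alkoxide by hydride transfer; the para position is blocked, so only the ortho aldehyde can form.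

Step 5
Reactants: 6 ethyl 2-(bromomethyl)acrylate; 7 (1S,4S,5S)-isothiocineole [(1S,4S,5S)-4,7,7-trimethyl-6-thiabicyclo[3.2.1]octane]
Product: 8 (1S,4S,5S)-6-[2-(ethoxycarbonyl)prop-2-en-1-yl]-4,7,7-trimethyl-6-thiabicyclo[3.2.1]octan-6-ium triflate (allyl group expected on the exo lone pair of sulfur)
Conditions: LiOTf, CH2Cl2/H2O, rt
Reagents that add atoms: lithium triflate, [Li+].[O-]S(=O)(=O)C(F)(F)F
Why: S-alkylation of a sulfide by a reactive allylic bromide (SN2 or SN2′ gives the same salt) with anion metathesis to the non-nucleophilic triflate; the less hindered exo lone pair should react, giving one diastereomer at sulfur.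

Step 6
Reactants: 5 2-hydroxy-5-[(1R)-1-(tert-butyldimethylsilyloxy)ethyl]benzaldehyde; 8 the sulfonium triflate
Product: 12 ethyl 2-[(2R,3S)-3-hydroxy-5-[(1R)-1-(tert-butyldimethylsilyloxy)ethyl]-2,3-dihydro-1-benzofuran-2-yl]prop-2-enoate (2,3-trans), via sulfonium ylide 9 (not isolated), via anti betaine 10 (not isolated), via trans vinyl epoxide phenoxide 11 (not isolated)
Conditions: 8 (1.3 equiv), Cs2CO3 (2.5 equiv), MeCN, 0 °C to rt
Reagents that add atoms: none
Why: Proposed new method: Cs2CO3 converts 8 into ylide 9, whose carbon adds to the formyl group of 5 (C2–C3 bond) to give the anti betaine 10; its alkoxide expels the sulfide in a 3-exo-tet closure to the trans vinyl epoxide 11, and the ortho phenoxide then opens the epoxide at the allylic carbon with inversion (O1–C2 bond), so that the net result is replacement of the sulfide at C2 by O1. The closest known reactions are the trans-selective (4+1) annulations of salicylaldehydes with carbonyl-stabilised sulfonium ylides and of salicyl imines with allylic ylides from Morita–Baylis–Hillman carbonates, together with the epoxidation of aldehydes by allylic sulfonium ylides of chiral sulfides; the untested element is an ester-bearing allylic ylide of a chiral sulfide acting on a free salicylaldehyde. Ring B closes by a 5-endo epoxide opening (intramolecular SN2), which should be feasible because the attacked carbon is allylic and the only alternative is a four-membered ring. C2 is fixed by the ylide face that the bicyclic sulfide leaves open and is inverted twice (net retention), C3 follows from the anti course of the addition that leads to the trans epoxide and is not touched by the opening, so the alcohol is 2,3-trans, and the (R) centre of the side chain is a remote spectator. The step needs ylide attack on the carbonyl in preference to O-allylation of the phenoxide, and closure through the epoxide instead of direct displacement of the sulfide by the phenoxide: the phenoxide of 5 is delocalised into the formyl group and is a weak nucleophile, the preformed triflate salt leaves no free allyl bromide in the flask, the betaine alkoxide is the nearer and stronger nucleophile, and the para substituent is a silyl ether that the phenoxide cannot expel as a quinone methide.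

Step 7
Reactants: 12 ethyl 2-[(2R,3S)-3-hydroxy-5-[(1R)-1-(tert-butyldimethylsilyloxy)ethyl]-2,3-dihydro-1-benzofuran-2-yl]prop-2-enoate
Product: 13 (2R,3S)-2-(3-hydroxyprop-1-en-2-yl)-5-[(1R)-1-(tert-butyldimethylsilyloxy)ethyl]-2,3-dihydro-1-benzofuran-3-ol
Conditions: i-Bu2AlH (DIBAL-H, 4 equiv), CH2Cl2, −78 to −20 °C; aqueous potassium sodium tartrate
Reagents that add atoms: none
Why: 1,2-Reduction of an α,β-unsaturated ester to the allylic alcohol by DIBAL-H at low temperature; the silyl ether, the aryl ether and both ring stereocentres are untouched, and the free C3 hydroxyl only consumes one equivalent of hydride.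

Step 8
Reactants: 13 (2R,3S)-2-(3-hydroxyprop-1-en-2-yl)-5-[(1R)-1-(tert-butyldimethylsilyloxy)ethyl]-2,3-dihydro-1-benzofuran-3-ol
Product: 14 (2R,3S)-2-[3-(tert-butyldiphenylsilyloxy)prop-1-en-2-yl]-5-[(1R)-1-(tert-butyldimethylsilyloxy)ethyl]-2,3-dihydro-1-benzofuran-3-ol
Conditions: TBDPSCl (1.05 equiv), imidazole, CH2Cl2, 0 °C
Reagents that add atoms: tert-butyldiphenylsilyl chloride, CC(C)(C)[Si](Cl)(c1ccccc1)c1ccccc1
Why: Selective silylation in which the bulky silyl chloride takes the primary allylic hydroxyl and leaves the hindered secondary benzylic C3 hydroxyl free; TBDPS is chosen because it outlasts a secondary TBS ether under the buffered HF used later.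

Step 9
Reactants: 14 (2R,3S)-2-[3-(tert-butyldiphenylsilyloxy)prop-1-en-2-yl]-5-[(1R)-1-(tert-butyldimethylsilyloxy)ethyl]-2,3-dihydro-1-benzofuran-3-ol; 15 isovaleric acid (3-methylbutanoic acid)
Product: 16 (2R,3R)-2-[3-(tert-butyldiphenylsilyloxy)prop-1-en-2-yl]-5-[(1R)-1-(tert-butyldimethylsilyloxy)ethyl]-2,3-dihydro-1-benzofuran-3-yl 3-methylbutanoate (2,3-cis)
Conditions: PPh3, DIAD, toluene, 0 °C to rt
Reagents that add atoms: none
Why: Mitsunobu reaction, in which the C3 hydroxyl is activated as its oxyphosphonium ion and displaced by isovalerate in an SN2 step, so that C3 goes from S to R and the ester ends up cis to the C2 substituent; no conjugate acceptor and no other free hydroxyl is present at this stage.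

Step 10
Reactants: 16 (2R,3R)-2-[3-(tert-butyldiphenylsilyloxy)prop-1-en-2-yl]-5-[(1R)-1-(tert-butyldimethylsilyloxy)ethyl]-2,3-dihydro-1-benzofuran-3-yl 3-methylbutanoate
Product: 17 (2R,3R)-2-[3-(tert-butyldiphenylsilyloxy)prop-1-en-2-yl]-5-[(1R)-1-hydroxyethyl]-2,3-dihydro-1-benzofuran-3-yl 3-methylbutanoate
Conditions: HF·pyridine, pyridine, THF, 0 °C
Reagents that add atoms: none
Why: Fluoride-mediated desilylation under buffered, mildly acidic conditions, where a TBS ether is cleaved much faster than a TBDPS ether; the medium is neither basic enough to eliminate the cis C3 ester nor acidic enough to ionise the benzylic C–O bonds.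

Step 11
Reactants: 17 (2R,3R)-2-[3-(tert-butyldiphenylsilyloxy)prop-1-en-2-yl]-5-[(1R)-1-hydroxyethyl]-2,3-dihydro-1-benzofuran-3-yl 3-methylbutanoate; 18 (R)-2-methylbutanoic acid
Product: 19 (1R)-1-[(2R,3R)-2-[3-(tert-butyldiphenylsilyloxy)prop-1-en-2-yl]-3-(3-methylbutanoyloxy)-2,3-dihydro-1-benzofuran-5-yl]ethyl (2R)-2-methylbutanoate
Conditions: EDC·HCl, DMAP (0.2 equiv), CH2Cl2, 0 °C to rt
Reagents that add atoms: none
Why: Steglich esterification, which acylates the O–H bond and therefore retains the carbinol configuration; a simple α-alkyl acid should not epimerise under carbodiimide activation.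

Step 12
Reactants: 19 (1R)-1-[(2R,3R)-2-[3-(tert-butyldiphenylsilyloxy)prop-1-en-2-yl]-3-(3-methylbutanoyloxy)-2,3-dihydro-1-benzofuran-5-yl]ethyl (2R)-2-methylbutanoate
Product: 20 (1R)-1-[(2R,3R)-2-(3-hydroxyprop-1-en-2-yl)-3-(3-methylbutanoyloxy)-2,3-dihydro-1-benzofuran-5-yl]ethyl (2R)-2-methylbutanoate
Conditions: TBAF, AcOH (1:1), THF, 0 °C to rt
Reagents that add atoms: none
Why: Fluoride cleavage of the primary silyl ether, buffered by acetic acid so that the liberated alkoxide neither attacks the two esters nor triggers elimination across C2–C3.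

Step 13
Reactants: 20 (1R)-1-[(2R,3R)-2-(3-hydroxyprop-1-en-2-yl)-3-(3-methylbutanoyloxy)-2,3-dihydro-1-benzofuran-5-yl]ethyl (2R)-2-methylbutanoate
Product: 21 (1R)-1-[(2R,3R)-3-(3-methylbutanoyloxy)-2-(3-oxoprop-1-en-2-yl)-2,3-dihydro-1-benzofuran-5-yl]ethyl (2R)-2-methylbutanoate (CNP0154159.2)
Conditions: MnO2 (activated, excess), CH2Cl2, rt; filtration
Reagents that add atoms: none
Why: Allylic oxidation with MnO2 turns the primary allylic alcohol into the enal under neutral, heterogeneous conditions; no other oxidisable hydroxyl remains, and no nucleophile or base that could attack the sensitive enal is present.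

Compound list

1 | 4-acetoxyacetophenone (4-acetylphenyl acetate) | CC(=O)Oc1ccc(C(C)=O)cc1 | starting material
2 | 4-[(1R)-1-hydroxyethyl]phenyl acetate | CC(=O)Oc1ccc([C@@H](C)O)cc1 | intermediate
3 | 4-[(1R)-1-(tert-butyldimethylsilyloxy)ethyl]phenyl acetate | CC(=O)Oc1ccc([C@@H](C)O[Si](C)(C)C(C)(C)C)cc1 | intermediate
4 | 4-[(1R)-1-(tert-butyldimethylsilyloxy)ethyl]phenol | Oc1ccc([C@@H](C)O[Si](C)(C)C(C)(C)C)cc1 | intermediate
5 | 2-hydroxy-5-[(1R)-1-(tert-butyldimethylsilyloxy)ethyl]benzaldehyde | O=Cc1cc([C@@H](C)O[Si](C)(C)C(C)(C)C)ccc1O | intermediate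
6 | ethyl 2-(bromomethyl)acrylate | C=C(CBr)C(=O)OCC | starting material
7 | (1S,4S,5S)-isothiocineole, (1S,4S,5S)-4,7,7-trimethyl-6-thiabicyclo[3.2.1]octane | C[C@H]1CC[C@H]2C[C@@H]1SC2(C)C | starting material
8 | (1S,4S,5S)-6-[2-(ethoxycarbonyl)prop-2-en-1-yl]-4,7,7-trimethyl-6-thiabicyclo[3.2.1]octan-6-ium triflate, allyl group exo on sulfur | C[C@H]1CC[C@H]2C[C@@H]1[S@+](CC(=C)C(=O)OCC)C2(C)C.[O-]S(=O)(=O)C(F)(F)F | intermediate
9 | sulfonium ylide of 8 (carbanion at the S-bound allylic carbon) | C[C@H]1CC[C@H]2C[C@@H]1[S@+]([CH-]C(=C)C(=O)OCC)C2(C)C | intermediate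
10 | anti betaine: alkoxide at the future C3, sulfonium at the future C2, as its caesium phenoxide | C[C@H]1CC[C@H]2C[C@@H]1[S@+]([C@H](C(=C)C(=O)OCC)[C@@H]([O-])c3cc([C@@H](C)O[Si](C)(C)C(C)(C)C)ccc3[O-])C2(C)C.[Cs+] | intermediate
11 | caesium 2-[(2S,3S)-3-(1-ethoxycarbonylvinyl)oxiran-2-yl]-4-[(1R)-1-(tert-butyldimethylsilyloxy)ethyl]phenoxide (trans vinyl epoxide) | C=C(C(=O)OCC)[C@@H]1O[C@H]1c2cc([C@@H](C)O[Si](C)(C)C(C)(C)C)ccc2[O-].[Cs+] | intermediate
12 | ethyl 2-[(2R,3S)-3-hydroxy-5-[(1R)-1-(tert-butyldimethylsilyloxy)ethyl]-2,3-dihydro-1-benzofuran-2-yl]prop-2-enoate | C=C(C(=O)OCC)[C@H]1Oc2ccc([C@@H](C)O[Si](C)(C)C(C)(C)C)cc2[C@@H]1O | intermediate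
13 | (2R,3S)-2-(3-hydroxyprop-1-en-2-yl)-5-[(1R)-1-(tert-butyldimethylsilyloxy)ethyl]-2,3-dihydro-1-benzofuran-3-ol | C=C(CO)[C@H]1Oc2ccc([C@@H](C)O[Si](C)(C)C(C)(C)C)cc2[C@@H]1O | intermediate
14 | (2R,3S)-2-[3-(tert-butyldiphenylsilyloxy)prop-1-en-2-yl]-5-[(1R)-1-(tert-butyldimethylsilyloxy)ethyl]-2,3-dihydro-1-benzofuran-3-ol | C=C(CO[Si](c3ccccc3)(c4ccccc4)C(C)(C)C)[C@H]1Oc2ccc([C@@H](C)O[Si](C)(C)C(C)(C)C)cc2[C@@H]1O | intermediate
15 | isovaleric acid (3-methylbutanoic acid) | CC(C)CC(=O)O | starting material
16 | (2R,3R)-2-[3-(tert-butyldiphenylsilyloxy)prop-1-en-2-yl]-5-[(1R)-1-(tert-butyldimethylsilyloxy)ethyl]-2,3-dihydro-1-benzofuran-3-yl 3-methylbutanoate | C=C(CO[Si](c3ccccc3)(c4ccccc4)C(C)(C)C)[C@H]1Oc2ccc([C@@H](C)O[Si](C)(C)C(C)(C)C)cc2[C@H]1OC(=O)CC(C)C | intermediate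
17 | (2R,3R)-2-[3-(tert-butyldiphenylsilyloxy)prop-1-en-2-yl]-5-[(1R)-1-hydroxyethyl]-2,3-dihydro-1-benzofuran-3-yl 3-methylbutanoate | C=C(CO[Si](c3ccccc3)(c4ccccc4)C(C)(C)C)[C@H]1Oc2ccc([C@@H](C)O)cc2[C@H]1OC(=O)CC(C)C | intermediate
18 | (R)-2-methylbutanoic acid | CC[C@@H](C)C(=O)O | starting material
19 | (1R)-1-[(2R,3R)-2-[3-(tert-butyldiphenylsilyloxy)prop-1-en-2-yl]-3-(3-methylbutanoyloxy)-2,3-dihydro-1-benzofuran-5-yl]ethyl (2R)-2-methylbutanoate | C=C(CO[Si](c3ccccc3)(c4ccccc4)C(C)(C)C)[C@H]1Oc2ccc([C@@H](C)OC(=O)[C@H](C)CC)cc2[C@H]1OC(=O)CC(C)C | intermediate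
20 | (1R)-1-[(2R,3R)-2-(3-hydroxyprop-1-en-2-yl)-3-(3-methylbutanoyloxy)-2,3-dihydro-1-benzofuran-5-yl]ethyl (2R)-2-methylbutanoate | C=C(CO)[C@H]1Oc2ccc([C@@H](C)OC(=O)[C@H](C)CC)cc2[C@H]1OC(=O)CC(C)C | intermediate
21 | (1R)-1-[(2R,3R)-3-(3-methylbutanoyloxy)-2-(3-oxoprop-1-en-2-yl)-2,3-dihydro-1-benzofuran-5-yl]ethyl (2R)-2-methylbutanoate | C=C(C=O)[C@H]1Oc2ccc([C@@H](C)OC(=O)[C@H](C)CC)cc2[C@H]1OC(=O)CC(C)C | target

Total step count: 13. Longest linear sequence: 12 steps (steps 1–4 and 6–13, from 4-acetoxyacetophenone); step 5 is a one-step side branch.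

Steps most likely to fail

1. Step 6 (Proposed new method). Three things could go wrong:
- The phenoxide may be allylated on oxygen by the salt (SN2′) faster than the ylide adds to the deactivated carbonyl.
- The ylide may show poor face selectivity.
- Direct displacement of the sulfide by the phenoxide may compete with closure through the epoxide; that inverts C2 once instead of twice and would erode the configuration of ring B.

The fallback separates the two bond formations with known reactions; it sets out from 5 and comes back at 12. The phenol of 5 is silylated (TIPSCl, imidazole, DMF) to give 2-(triisopropylsilyloxy)-5-[(1R)-1-(tert-butyldimethylsilyloxy)ethyl]benzaldehyde F1, which has no phenoxide to be allylated. Salt 8 and Cs2CO3 in MeCN then carry out an ordinary sulfonium ylide epoxidation of this aldehyde. This should give the trans vinyl epoxide ethyl 2-[(2S,3S)-3-{2-(triisopropylsilyloxy)-5-[(1R)-1-(tert-butyldimethylsilyloxy)ethyl]phenyl}oxiran-2-yl]prop-2-enoate F2, with the same ylide face as in the one-flask version. One equivalent of TBAF in THF at 0 °C removes only the aryl silyl ether, and the released phenoxide opens the epoxide at the allylic carbon with inversion to give 12. The pathway through the epoxide is then the only one available.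

2. Step 9. The activated C3–O bond is benzylic and ortho to the ring oxygen, so it may ionise; that would give the ester without clean inversion or lose a proton from C2 to form the aromatic benzofuran. The carboxylate must also approach from the face that carries the C2 substituent.

The fallback replaces substitution by an oxidation–reduction sequence; it sets out from 14 and comes back at 16. Dess–Martin periodinane (NaHCO3, CH2Cl2, 0 °C) should oxidise 14 to the ketone (2R)-2-[3-(tert-butyldiphenylsilyloxy)prop-1-en-2-yl]-5-[(1R)-1-(tert-butyldimethylsilyloxy)ethyl]-1-benzofuran-3(2H)-one F3. Its C2–H is acidic, so it is kept cold, away from base, and reduced at once. Luche reduction (NaBH4, CeCl3·7H2O, MeOH, −78 °C) delivers hydride anti to the C2 substituent and should give the cis alcohol (2R,3R)-2-[3-(tert-butyldiphenylsilyloxy)prop-1-en-2-yl]-5-[(1R)-1-(tert-butyldimethylsilyloxy)ethyl]-2,3-dihydro-1-benzofuran-3-ol F4. Acylation with isovaleryl chloride and pyridine in CH2Cl2 at 0 °C then gives 16.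

3. Step 10. The secondary benzylic TBS ether and the primary TBDPS ether may not differ enough in rate, so the primary silyl ether may be lost before the secondary one is fully cleaved.

The fallback moves the selectivity from a deprotection to a protection; it sets out from 16 and comes back at 17. Both silyl ethers are removed (TBAF, AcOH, THF, rt) to give the diol (2R,3R)-2-(3-hydroxyprop-1-en-2-yl)-5-[(1R)-1-hydroxyethyl]-2,3-dihydro-1-benzofuran-3-yl 3-methylbutanoate F5. TBDPSCl (1.0 equiv) and imidazole in CH2Cl2 at −20 °C then silylate only the primary allylic hydroxyl and return 17.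

Further compounds

F1 | step 6 | 2-(triisopropylsilyloxy)-5-[(1R)-1-(tert-butyldimethylsilyloxy)ethyl]benzaldehyde | O=Cc1cc([C@@H](C)O[Si](C)(C)C(C)(C)C)ccc1O[Si](C(C)C)(C(C)C)C(C)C
F2 | step 6 | ethyl 2-[(2S,3S)-3-{2-(triisopropylsilyloxy)-5-[(1R)-1-(tert-butyldimethylsilyloxy)ethyl]phenyl}oxiran-2-yl]prop-2-enoate | C=C(C(=O)OCC)[C@@H]1O[C@H]1c2cc([C@@H](C)O[Si](C)(C)C(C)(C)C)ccc2O[Si](C(C)C)(C(C)C)C(C)C
F3 | step 9 | (2R)-2-[3-(tert-butyldiphenylsilyloxy)prop-1-en-2-yl]-5-[(1R)-1-(tert-butyldimethylsilyloxy)ethyl]-1-benzofuran-3(2H)-one | C=C(CO[Si](c3ccccc3)(c4ccccc4)C(C)(C)C)[C@H]1Oc2ccc([C@@H](C)O[Si](C)(C)C(C)(C)C)cc2C1=O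
F4 | step 9 | (2R,3R)-2-[3-(tert-butyldiphenylsilyloxy)prop-1-en-2-yl]-5-[(1R)-1-(tert-butyldimethylsilyloxy)ethyl]-2,3-dihydro-1-benzofuran-3-ol | C=C(CO[Si](c3ccccc3)(c4ccccc4)C(C)(C)C)[C@H]1Oc2ccc([C@@H](C)O[Si](C)(C)C(C)(C)C)cc2[C@H]1O
F5 | step 10 | (2R,3R)-2-(3-hydroxyprop-1-en-2-yl)-5-[(1R)-1-hydroxyethyl]-2,3-dihydro-1-benzofuran-3-yl 3-methylbutanoate | C=C(CO)[C@H]1Oc2ccc([C@@H](C)O)cc2[C@H]1OC(=O)CC(C)C
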